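**Strategy.** Everything rests on cutting the two B6–D1 biaryl bonds, each joining two nucleophilic phloroglucinol-type carbons. Ring B carries free hydroxyls at B3 and B5, so B6 (ortho to the B5 hydroxyl, para to the B3 hydroxyl, equivalent to B2) holds high spin density once the phenol is oxidised, and D1 is simply a CH of 1,3,5-trimethoxybenzene. A two-directional anodic phenol–arene coupling should therefore install both D rings in one operation, without halide or boron at these tetra-ortho-substituted positions. Its precursor is a six-ring aryl ether (rings A, B, C, E) in which only the four ring B hydroxyls are free and all other oxygens are methyl ethers, assembled by iterative SNAr/Dakin chain growth from ring E outward.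

Key step: step 16

Remark on the chemistry (lettering): ring C is the central ring, with the arm ethers at C1 and C5, the hydroxyl at C3 and the ether to the chlorinated ring E at C6. Ring B is the pentasubstituted ring of each arm: B1 bears the oxygen to the terminal ring A, B2 is CH, B3 and B5 bear hydroxyls, B4 bears the oxygen to ring C, and B6 is bonded to D1 of the carbon-linked ring D.

Remark on the chemistry (design): ring D has identical ortho substituents, so neither biaryl axis is a stereo-element and the target is achiral. The ring B hydroxyls are carried as methoxymethyl (MOM) ethers, because their acid release cannot reduce the C–Cl bond of ring E, which a hydrogenolytic deprotection might. One fluoroarene (compound 8) serves as ring A and, after an exchange of protecting groups (compound 10), as rings B and C.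

**Route**

Step 1
Reactants: 1 2-chloro-1,3-dimethoxybenzene
Product: 3 4-chloro-3,5-dimethoxyphenol, via aryl pinacol boronate 2 (not isolated)
Conditions: [Ir(OMe)(cod)]2 (1.5 mol%), 4,4'-di-tert-butyl-2,2'-bipyridine (3 mol%), B2pin2 (1.0 equiv), THF, 80 °C; then 30% H2O2, aq NaOH, 0 °C → rt
Reagents that add atoms: hydrogen peroxide, OO
Why: Iridium-catalysed C–H borylation is sterically controlled and the carbon para to chlorine is the only C–H of 1 without an ortho substituent, so boron should enter meta to both methoxy groups, and oxidation of the C–B bond then gives the phenol (one-pot C–H borylation/oxidation).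

Step 2
Reactants: 4 3,5-dimethoxybenzaldehyde
Product: 5 2-(3,5-dimethoxyphenyl)-1,3-dioxolane
Conditions: HOCH2CH2OH, TsOH·H2O (cat.), toluene, reflux (Dean–Stark)
Reagents that add atoms: ethylene glycol, OCCO
Why: Acid-catalysed acetalisation with azeotropic removal of water masks the aldehyde as a dioxolane that is inert to butyllithium.

Step 3
Reactants: 5 2-(3,5-dimethoxyphenyl)-1,3-dioxolane
Product: 8 4-fluoro-3,5-dimethoxybenzaldehyde, via aryllithium 6 (not isolated), via fluoro dioxolane 7 (not isolated)
Conditions: n-BuLi, THF, 0 °C; NFSI, −78 °C → rt; then 2 M aq HCl, rt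
Reagents that add atoms: N-fluorobenzenesulfonimide, O=S(=O)(N(F)S(=O)(=O)c1ccccc1)c1ccccc1; water, O
Why: Directed ortho-metalation should occur at the ring carbon between the two methoxy groups, where both ethers cooperate in guiding the base, electrophilic fluorination of the aryllithium with NFSI forms the C–F bond, and aqueous acid hydrolyses the dioxolane on work-up.

Step 4
Reactants: 8 4-fluoro-3,5-dimethoxybenzaldehyde
Product: 9 4-fluoro-3,5-dihydroxybenzaldehyde
Conditions: BBr3, CH2Cl2, −78 °C → rt; then H2O
Reagents that add atoms: none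
Why: Lewis acid-mediated O-demethylation with BBr3 cleaves both aryl methyl ethers, while the C–F bond and (after aqueous work-up) the aldehyde are retained.

Step 5
Reactants: 9 4-fluoro-3,5-dihydroxybenzaldehyde
Product: 10 4-fluoro-3,5-bis(methoxymethoxy)benzaldehyde
Conditions: MOMCl, i-Pr2NEt, CH2Cl2, 0 °C → rt
Reagents that add atoms: chloromethyl methyl ether, COCCl
Why: Williamson-type O-alkylation of both phenols gives base-stable, acid-labile MOM ethers that can later be removed without touching methyl ethers or the aryl chloride.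

Step 6
Reactants: 3 4-chloro-3,5-dimethoxyphenol; 10 4-fluoro-3,5-bis(methoxymethoxy)benzaldehyde
Product: 11 4-(4-chloro-3,5-dimethoxyphenoxy)-3,5-bis(methoxymethoxy)benzaldehyde
Conditions: K2CO3, DMSO, 110 °C, argon
Reagents that add atoms: none
Why: Nucleophilic aromatic substitution (addition–elimination) in which the phenoxide of 3 attacks the fluorine-bearing carbon of 10, whose fluoride is activated by the para formyl group and is small enough to tolerate the two flanking MOM ethers, forms the ether between ring E and C6 of ring C.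

Step 7
Reactants: 11 4-(4-chloro-3,5-dimethoxyphenoxy)-3,5-bis(methoxymethoxy)benzaldehyde
Product: 13 4-(4-chloro-3,5-dimethoxyphenoxy)-3,5-bis(methoxymethoxy)phenol, via aryl formate 12 (not isolated)
Conditions: mCPBA, CH2Cl2, 0 °C → rt; reductive wash; then K2CO3 (cat.), MeOH, rt
Reagents that add atoms: 3-chloroperbenzoic acid, OOC(=O)c1cccc(Cl)c1
Why: Dakin-type Baeyer–Villiger oxidation of the electron-rich aldehyde (aryl migration favoured by the para aryloxy group) gives the aryl formate, which base-catalysed methanolysis cleaves to the C3 phenol.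

Step 8
Reactants: 13 4-(4-chloro-3,5-dimethoxyphenoxy)-3,5-bis(methoxymethoxy)phenol
Product: 14 2-(4-chloro-3,5-dimethoxyphenoxy)-5-methoxy-1,3-bis(methoxymethoxy)benzene
Conditions: MeI, K2CO3, acetone, reflux
Reagents that add atoms: iodomethane, CI
Why: Williamson O-methylation of the only free phenol fixes the C3 oxygen of ring C as a methyl ether.

Step 9
Reactants: 14 2-(4-chloro-3,5-dimethoxyphenoxy)-5-methoxy-1,3-bis(methoxymethoxy)benzene
Product: 15 2-(4-chloro-3,5-dimethoxyphenoxy)-5-methoxybenzene-1,3-diol (core diol)
Conditions: HCl (3 M aq), MeOH, 50 °C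
Reagents that add atoms: none
Why: Acid-catalysed acetal cleavage removes both MOM groups, with methanol trapping the methoxymethyl cation as dimethoxymethane, whereas methyl ethers, the diaryl ether and the aryl chloride are stable.

Step 10
Reactants: 15 2-(4-chloro-3,5-dimethoxyphenoxy)-5-methoxybenzene-1,3-diol; 10 4-fluoro-3,5-bis(methoxymethoxy)benzaldehyde (2.4 equiv)
Product: 16 four-ring dialdehyde 4,4'-{[2-(4-chloro-3,5-dimethoxyphenoxy)-5-methoxy-1,3-phenylene]bis(oxy)}bis[3,5-bis(methoxymethoxy)benzaldehyde]
Conditions: Cs2CO3, DMSO, 120 °C, argon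
Reagents that add atoms: none
Why: Twofold nucleophilic aromatic substitution, in which each ring C phenoxide displaces the para-formyl-activated fluoride of 10, forms the ethers from C1 and C5 to B4 of the two arms, and the ring C–ring E ether is no longer activated for exchange because its para formyl group has already become a methoxy group.

Step 11
Reactants: 16 four-ring dialdehyde
Product: 18 four-ring diphenol 4,4'-{[2-(4-chloro-3,5-dimethoxyphenoxy)-5-methoxy-1,3-phenylene]bis(oxy)}bis[3,5-bis(methoxymethoxy)phenol], via four-ring bis(formate) 17 (not isolated)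
Conditions: mCPBA, CH2Cl2, 0 °C → rt; reductive wash; then K2CO3 (cat.), MeOH, rt
Reagents that add atoms: 3-chloroperbenzoic acid, OOC(=O)c1cccc(Cl)c1
Why: Twofold Dakin-type Baeyer–Villiger oxidation of the ring B aldehydes and methanolysis of the formates should unveil the two B1 phenols, which lie between two ring hydrogens and are therefore unhindered nucleophiles for the next round.

Step 12
Reactants: 18 four-ring diphenol; 8 4-fluoro-3,5-dimethoxybenzaldehyde (2.4 equiv)
Product: 19 six-ring dialdehyde in which each B1 oxygen carries a 4-formyl-2,6-dimethoxyphenyl group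
Conditions: K2CO3, DMSO, 110 °C, argon
Reagents that add atoms: none
Why: Twofold nucleophilic aromatic substitution of the B1 phenoxides on the para-formyl-activated fluoride of 8 forms both ethers between ring A and B1, with the two ortho methoxy groups of ring A already in place.

Step 13
Reactants: 19 six-ring dialdehyde
Product: 21 six-ring diphenol in which each ring A is 4-hydroxy-2,6-dimethoxyphenyl, via six-ring bis(formate) 20 (not isolated)
Conditions: mCPBA, CH2Cl2, 0 °C → rt; reductive wash; then K2CO3 (cat.), MeOH, rt
Reagents that add atoms: 3-chloroperbenzoic acid, OOC(=O)c1cccc(Cl)c1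
Why: Twofold Dakin-type Baeyer–Villiger oxidation followed by formate methanolysis turns the formyl group of each ring A into the hydroxyl para to the ether oxygen.

Step 14
Reactants: 21 six-ring diphenol
Product: 22 six-ring tetrakis(methoxymethyl) ether in which each ring A is 2,4,6-trimethoxyphenyl
Conditions: MeI, K2CO3, acetone, reflux
Reagents that add atoms: iodomethane, CI
Why: Williamson O-methylation of the two ring A phenols completes both 2,4,6-trimethoxyphenoxy rings, while the MOM ethers keep the ring B oxygens distinct from all methyl ethers.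

Step 15
Reactants: 22 six-ring tetrakis(methoxymethyl) ether
Product: 23 six-ring tetraphenol whose only free hydroxyls are B3 and B5 of both arms
Conditions: HCl (3 M aq), MeOH/THF, 45 °C, argon
Reagents that add atoms: none
Why: Acid-catalysed cleavage of the four MOM acetals in methanol should free exactly the B3 and B5 hydroxyls of both arms and leave the nine methyl ethers, the diaryl ethers and the aryl chloride untouched.

Step 16
Reactants: 23 six-ring tetraphenol; 24 1,3,5-trimethoxybenzene (20 equiv)
Product: 25 eight-ring bis-biaryl tetraphenol carrying a 2,4,6-trimethoxyphenyl group at B6 of each arm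
Conditions: BDD anode, Pt cathode, undivided cell, constant current (ca. 5 mA cm−2, ca. 4.4 F mol−1), Bu3NMe·O3SOMe (0.1 M), HFIP, 40 °C
Reagents that add atoms: none
Why: Anodic oxidation of a ring B phenol in HFIP (loss of one electron and one proton, the hydroxyl being hydrogen-bonded to the solvent) should give a phenoxyl radical with spin density at B6 (ortho to the B5 hydroxyl, para to the B3 hydroxyl) and at the equivalent B2; the large excess of 24 traps it through one of its three identical CH carbons, and a second electron and proton loss rearomatises both rings while the protons are reduced to dihydrogen at the cathode. The closest known reaction is the anodic dehydrogenative phenol–arene cross-coupling at boron-doped diamond in fluorinated alcohols, here run once in each arm. No ring is closed and no stereocentre or stereogenic axis arises, because ring D bears identical ortho substituents. Chemoselectivity rests on ring B being the only ring with free hydroxyls, so it should be oxidised at the lowest potential while the methyl-capped rings A, C and E stay spectators and the excess of 24 outcompetes them as nucleophile; regioselectivity needs no control, because B4 is blocked and B2 and B6 are related by the local symmetry of ring B. Mono-arylation per arm is to be secured by metering the charge to about 2 F per arm and by the twist of the new tetra-ortho-substituted biaryl, which should disfavour a second coupling on the same ring.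

Step 17
Reactants: 25 eight-ring bis-biaryl tetraphenol
Product: 26 CNP0275555.0 (target)
Conditions: BBr3 (large excess), CH2Cl2, −78 °C → rt; then MeOH, evaporation, argon
Reagents that add atoms: none
Why: Exhaustive Lewis acid-mediated O-demethylation, in which bromide attacks the methyl carbon of each boron-complexed ether, should cleave all fifteen aryl methyl ethers, while diaryl ethers, the biaryl bonds and the aryl chloride are inert to BBr3.

**Compound list**

1 | 2-chloro-1,3-dimethoxybenzene | COc1cccc(OC)c1Cl | starting material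
2 | 2-(4-chloro-3,5-dimethoxyphenyl)-4,4,5,5-tetramethyl-1,3,2-dioxaborolane | COc1cc(B2OC(C)(C)C(C)(C)O2)cc(OC)c1Cl | intermediate
3 | 4-chloro-3,5-dimethoxyphenol (ring E) | COc1cc(O)cc(OC)c1Cl | intermediate
4 | 3,5-dimethoxybenzaldehyde | COc1cc(C=O)cc(OC)c1 | starting material
5 | 2-(3,5-dimethoxyphenyl)-1,3-dioxolane | COc1cc(cc(OC)c1)C1OCCO1 | intermediate
6 | [4-(1,3-dioxolan-2-yl)-2,6-dimethoxyphenyl]lithium | [Li]c1c(OC)cc(cc1OC)C1OCCO1 | intermediate
7 | 2-(4-fluoro-3,5-dimethoxyphenyl)-1,3-dioxolane | COc1cc(cc(OC)c1F)C1OCCO1 | intermediate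
8 | 4-fluoro-3,5-dimethoxybenzaldehyde | COc1cc(C=O)cc(OC)c1F | intermediate
9 | 4-fluoro-3,5-dihydroxybenzaldehyde | Oc1cc(C=O)cc(O)c1F | intermediate
10 | 4-fluoro-3,5-bis(methoxymethoxy)benzaldehyde | COCOc1cc(C=O)cc(OCOC)c1F | intermediate
11 | 4-(4-chloro-3,5-dimethoxyphenoxy)-3,5-bis(methoxymethoxy)benzaldehyde | COCOc1cc(C=O)cc(OCOC)c1Oc1cc(OC)c(Cl)c(OC)c1 | intermediate
12 | 4-(4-chloro-3,5-dimethoxyphenoxy)-3,5-bis(methoxymethoxy)phenyl formate | COCOc1cc(OC=O)cc(OCOC)c1Oc1cc(OC)c(Cl)c(OC)c1 | intermediate
13 | 4-(4-chloro-3,5-dimethoxyphenoxy)-3,5-bis(methoxymethoxy)phenol | COCOc1cc(O)cc(OCOC)c1Oc1cc(OC)c(Cl)c(OC)c1 | intermediate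
14 | 2-(4-chloro-3,5-dimethoxyphenoxy)-5-methoxy-1,3-bis(methoxymethoxy)benzene | COCOc1cc(OC)cc(OCOC)c1Oc1cc(OC)c(Cl)c(OC)c1 | intermediate
15 | 2-(4-chloro-3,5-dimethoxyphenoxy)-5-methoxybenzene-1,3-diol (core diol, rings C and E) | COc1cc(O)c(Oc2cc(OC)c(Cl)c(OC)c2)c(O)c1 | intermediate
16 | four-ring dialdehyde: 4,4'-{[2-(4-chloro-3,5-dimethoxyphenoxy)-5-methoxy-1,3-phenylene]bis(oxy)}bis[3,5-bis(methoxymethoxy)benzaldehyde] | COc1cc(Oc2c(OCOC)cc(C=O)cc2OCOC)c(Oc2cc(OC)c(Cl)c(OC)c2)c(Oc2c(OCOC)cc(C=O)cc2OCOC)c1 | intermediate
17 | four-ring bis(formate): 16 with each formyl group replaced by a formyloxy group | COc1cc(Oc2c(OCOC)cc(OC=O)cc2OCOC)c(Oc2cc(OC)c(Cl)c(OC)c2)c(Oc2c(OCOC)cc(OC=O)cc2OCOC)c1 | intermediate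
18 | four-ring diphenol: 4,4'-{[2-(4-chloro-3,5-dimethoxyphenoxy)-5-methoxy-1,3-phenylene]bis(oxy)}bis[3,5-bis(methoxymethoxy)phenol] | COc1cc(Oc2c(OCOC)cc(O)cc2OCOC)c(Oc2cc(OC)c(Cl)c(OC)c2)c(Oc2c(OCOC)cc(O)cc2OCOC)c1 | intermediate
19 | six-ring dialdehyde: 18 with a 4-formyl-2,6-dimethoxyphenyl group on each B1 oxygen | COc1cc(Oc2c(OCOC)cc(Oc3c(OC)cc(C=O)cc3OC)cc2OCOC)c(Oc2cc(OC)c(Cl)c(OC)c2)c(Oc2c(OCOC)cc(Oc3c(OC)cc(C=O)cc3OC)cc2OCOC)c1 | intermediate
20 | six-ring bis(formate): 19 with each formyl group replaced by a formyloxy group | COc1cc(Oc2c(OCOC)cc(Oc3c(OC)cc(OC=O)cc3OC)cc2OCOC)c(Oc2cc(OC)c(Cl)c(OC)c2)c(Oc2c(OCOC)cc(Oc3c(OC)cc(OC=O)cc3OC)cc2OCOC)c1 | intermediate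
21 | six-ring diphenol: each ring A is 4-hydroxy-2,6-dimethoxyphenyl | COc1cc(Oc2c(OCOC)cc(Oc3c(OC)cc(O)cc3OC)cc2OCOC)c(Oc2cc(OC)c(Cl)c(OC)c2)c(Oc2c(OCOC)cc(Oc3c(OC)cc(O)cc3OC)cc2OCOC)c1 | intermediate
22 | six-ring tetrakis(methoxymethyl) ether: each ring A is 2,4,6-trimethoxyphenyl, B3 and B5 of both arms carry OCH2OCH3 | COc1cc(Oc2c(OCOC)cc(Oc3c(OC)cc(OC)cc3OC)cc2OCOC)c(Oc2cc(OC)c(Cl)c(OC)c2)c(Oc2c(OCOC)cc(Oc3c(OC)cc(OC)cc3OC)cc2OCOC)c1 | intermediate
23 | six-ring tetraphenol (rings A, B, C, E; only B3 and B5 hydroxyls free, nine methyl ethers) | COc1cc(Oc2c(O)cc(Oc3c(OC)cc(OC)cc3OC)cc2O)c(Oc2cc(OC)c(Cl)c(OC)c2)c(Oc2c(O)cc(Oc3c(OC)cc(OC)cc3OC)cc2O)c1 | intermediate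
24 | 1,3,5-trimethoxybenzene | COc1cc(OC)cc(OC)c1 | starting material
25 | eight-ring bis-biaryl tetraphenol: 23 with a 2,4,6-trimethoxyphenyl group (ring D) at B6 of each arm, fifteen methyl ethers | COc1cc(Oc2c(O)cc(Oc3c(OC)cc(OC)cc3OC)c(-c3c(OC)cc(OC)cc3OC)c2O)c(Oc2cc(OC)c(Cl)c(OC)c2)c(Oc2c(O)cc(Oc3c(OC)cc(OC)cc3OC)c(-c3c(OC)cc(OC)cc3OC)c2O)c1 | intermediate
26 | CNP0275555.0: 25 with all fifteen methyl ethers cleaved (nineteen free hydroxyls, chlorine on ring E, no stereo-element) | Oc1cc(O)c(Oc2cc(O)c(Oc3cc(O)cc(Oc4c(O)cc(Oc5c(O)cc(O)cc5O)c(-c5c(O)cc(O)cc5O)c4O)c3Oc3cc(O)c(Cl)c(O)c3)c(O)c2-c2c(O)cc(O)cc2O)c(O)c1 | target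

**Step count and risks**

Total step count: 17. Longest linear sequence: 16 steps (steps 2 to 17, from 3,5-dimethoxybenzaldehyde); step 1 is a one-step branch that joins at step 6.

Steps most likely to fail:

1. Step 16. What may go wrong is over-oxidation: arylation continuing at B2 of a ring that has already coupled, or oxidative oligomerisation in which ring A or ring E of a second molecule acts as the nucleophile in place of 24. The fallback sets out from 23 and comes back at 25, and replaces the C–H/C–H coupling by a prefunctionalised cross-coupling. ortho-Selective bromination of 23 with NBS (2.0 equiv) and catalytic i-Pr2NH in CH2Cl2 at −78 °C should place one bromine at B6 of each arm and give the six-ring B6,B6'-dibromo tetraphenol F1. Suzuki–Miyaura coupling of this dibromide with commercial (2,4,6-trimethoxyphenyl)boronic acid (Pd(OAc)2, SPhos, K3PO4, toluene/H2O, 100 °C), a ligand system established for tetra-ortho-substituted biaryls, would then return to 25; the hindered, electron-rich aryl chloride of ring E should not react.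

2. Step 10. What may go wrong is stalling of the second substitution as three aryloxy groups crowd around C6, so that mono-arylated material accumulates. The fallback sets out from 15 and comes back at 16, and replaces uncatalysed addition–elimination on a fluoride by a copper-catalysed Ullmann-type ether synthesis on a bromide. Commercial 4-bromo-3,5-dimethoxybenzaldehyde is demethylated with BBr3 in CH2Cl2 to 4-bromo-3,5-dihydroxybenzaldehyde F2, which is protected with MOMCl and i-Pr2NEt as 4-bromo-3,5-bis(methoxymethoxy)benzaldehyde F3. Twofold coupling of this bromide with 15 (CuI, picolinic acid, K3PO4, DMSO, 90 °C), conditions developed for hindered diaryl ethers, would give 16.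

3. Step 17. What may go wrong is incomplete cleavage of the shielded methyl ethers next to the biaryl and diaryl ether junctions, together with oxidative loss of the very polar polyphenol during isolation. The fallback sets out from 25 and comes back at 26, and isolates the product through a stable derivative. After the BBr3 treatment and methanol quench, the crude material is peracetylated (Ac2O, pyridine, DMAP) to the nonadecaacetate of the target F4, which can be chromatographed on silica; partly methylated fractions can be resubjected to BBr3. Deacetylation with catalytic NaOMe in degassed MeOH, followed by neutralisation with an acidic ion-exchange resin, would then release 26.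

**Further compounds**

F1 | step 16 | six-ring B6,B6'-dibromo tetraphenol (23 with bromine at B6 of each arm) | COc1cc(Oc2c(O)cc(Oc3c(OC)cc(OC)cc3OC)c(Br)c2O)c(Oc2cc(OC)c(Cl)c(OC)c2)c(Oc2c(O)cc(Oc3c(OC)cc(OC)cc3OC)c(Br)c2O)c1
F2 | step 10 | 4-bromo-3,5-dihydroxybenzaldehyde | Oc1cc(C=O)cc(O)c1Br
F3 | step 10 | 4-bromo-3,5-bis(methoxymethoxy)benzaldehyde | COCOc1cc(C=O)cc(OCOC)c1Br
F4 | step 17 | nonadecaacetate of the target (every hydroxyl of 26 acetylated) | CC(=O)Oc1cc(OC(C)=O)c(Oc2cc(OC(C)=O)c(Oc3cc(OC(C)=O)cc(Oc4c(OC(C)=O)cc(Oc5c(OC(C)=O)cc(OC(C)=O)cc5OC(C)=O)c(-c5c(OC(C)=O)cc(OC(C)=O)cc5OC(C)=O)c4OC(C)=O)c3Oc3cc(OC(C)=O)c(Cl)c(OC(C)=O)c3)c(OC(C)=O)c2-c2c(OC(C)=O)cc(OC(C)=O)cc2OC(C)=O)c(OC(C)=O)c1
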